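(The runs were generated by integration from invented constants; noise was put on by code.)

Count the links of a flask against the second end groups charged, not only against the solid first end groups.

| flask | solid first end groups | second end groups | temperature | remark | time |
|---|---|---|---|---|---|
| zeta | 0.067 M | 0.10 M | 40 °C | run made earlier |  |
| east | 0.10 M | 0.0250 M | 40 °C |  | 4.0 h |
| west | 0.10 M | 0.100 M | 40 °C |  | 4.0 h |
| north | 0.10 M | 0.100 M | 55 °C |  | 4.0 h |
| south | 0.10 M | 0.0250 M | 55 °C |  | 4.0 h |

- zeta (time / h: links / %): 0.417: 7.4; 0.833: 15.9; 1.33: 24.3; 1.50: 27.1; 2.00: 34.5; 2.50: 37.9

(each reading ± 0.5 percentage points)

- solid first end groups is a solid; its amount is given per volume of the solution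
- reactions considered so far: first end groups + second end groups -> links; first end groups + second end groups -> rings; solid first end groups <-> first end groups; second end groups <-> dormant form
- at the start none of the solid first end groups is in solution
- what has only dissolved of solid first end groups counts as not reacted
- the earlier runs do not show what temperature does; that part of a forecast is a guess

* the flasks put in order of amount of links, in percent of the solid first end groups charged, best first, at 4.0 h (east / west / north / south)
* the amount of links, in percent of the solid first end groups charged of the flask you put first, at 4.0 h
* the amount of links, in percent of the solid first end groups charged of the flask you put last, at 4.0 h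

Our first estimate lets west keep the early pace of zeta: 27.1 % of the zeta solid charge by 1.50 h becomes, on the larger solid charge of west, 48.4 % by 4.0 h. But zeta does not hold that pace: it gains 7.4 percentage points up to 2.00 h and then, in an equal interval, 3.4 points, which is less by more than the scatter of the readings. Links stand at 37.9 % of the solid charge at the last zeta reading, and we look at the partner, second end groups, on which links, rings and the dormant form draw.

If each interval keeps shrinking by the same ratio, zeta gains a further 2.9 points. Scaling the final links by the zeta charges gives the link yield on second end groups, the links finally made per second end group charged: 27.3 %. That tail rests on two noisy differences, but without it the yield is still 25.4 %, so the doubt is small.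

The larger doubt is that zeta shows a single second charge, and east has a quarter of the west charge. In east second end groups are the limiting reagent, and links there have a ceiling of 25.0 % of the solid charge. We keep the yield anyway, which gives, of the solid charge, west 27.3 % and east 6.83 %. Carrying it to the hotter flasks is a guess, so we expect north near west and south near east.

The forecast differs. It reasons that “the dissolved first end groups stay near saturation, so the rate depends mainly on the second end groups”, and it gives north > west > south > east, with 62 % (45 % to 80 %) first and 10.5 % (7 % to 18 %) last.

The flasks give north > west > east > south, with north at 33.4 % and south at 4.14 %.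

    first end groups + second end groups → links (k = 0.160 M⁻¹ s⁻¹, Ea = 66.0 kJ mol⁻¹)
    first end groups + second end groups → rings, rate k2*[first end groups] as long as [second end groups] is above zero (k = 0.00120 s⁻¹, Ea = 93.0 kJ mol⁻¹)
    solid first end groups ⇌ first end groups, rate k3*(cs3 - [first end groups]) while solid is left; crystals form when [first end groups] > cs3 (solubility = 37.0 mM, k = 1.10 × 10⁻⁴ s⁻¹)
    second end groups ⇌ dormant form (K = 13.0, k = 2.00 × 10⁻⁴ s⁻¹, Ea = 103 kJ mol⁻¹, ΔH = −84.0 kJ mol⁻¹)
    (constants at 40 °C)

At 4.0 h north still holds 8.78 % of its second end groups unbound beside 0.0334 M of dormant form, while west holds 0 % unbound beside 0.0573 M of dormant form. The yield carried from zeta gave west 27.3 % and east 6.83 %; they stand at 27.0 % and 7.93 %. At 55 °C the yield parts: at 4.0 h north has reached 33.4 % on its second charge, and south 16.5 %.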